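**Retrosynthetic overview**

- Ring B is opened last in the retrosynthetic sense: the C1–O2 lactone bond is cut back to the C3 carbinol and an aryl methyl ester.
- Ring A is built rather than bought. Its C6 methoxyl and free C8 hydroxyl are meta to each other, with C8a carrying the C1 carbonyl and C4a carrying C4. This is the pattern a 1,3-dimethoxy-1-silyloxybutadiene lays onto an alkynoate, so C4a–C5 and C8–C8a are cut ([4+2], then loss of methanol).
- The ynoate dienophile is cut at the C4–alkyne bond (epoxide opening by lithiated methyl propiolate) and at C7'–C8' (butyl Grignard opening of a second epoxide).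
- Both carbinol centres (C3 R, C6' S) come from one twofold-symmetric (R,R)-1,2:8,9-diepoxynonane, made from nona-1,8-diene by bis-epoxidation and double hydrolytic kinetic resolution.
- Ring order: ring A (benzene) in step 8, then ring B (lactone) in step 9.

Key step: step 8

Assumption: the ketene acetal double bond of the diene is written as 1E; its geometry has no bearing on the outcome, because that carbon becomes sp3 in the cycloadduct and aromatic afterwards.

**Route**

Step 1
Reactants: 1 nona-1,8-diene
Product: 2 2,2'-(pentane-1,5-diyl)bis(oxirane) (1,2:8,9-diepoxynonane), mixture of the (R,R), (S,S) and meso forms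
Conditions: mCPBA (2.4 equiv), NaHCO3, CH2Cl2, 0 °C → rt
Reagents that add atoms: mCPBA (3-chloroperoxybenzoic acid), O=C(OO)c1cccc(Cl)c1
Why: Prilezhaev epoxidation of two isolated terminal alkenes is dependable; the two oxirane carbons form without control, so the statistical stereoisomer mixture is expected and is sorted in step 2.

Step 2
Reactants: 2 1,2:8,9-diepoxynonane (stereoisomer mixture)
Product: 3 (2R,2'R)-2,2'-(pentane-1,5-diyl)bis(oxirane) [(2R,8R)-1,2:8,9-diepoxynonane]
Conditions: (R,R)-(salen)Co(OAc) (2 mol%, trivalent cobalt; salen = N,N'-bis(3,5-di-tert-butylsalicylidene)cyclohexane-1,2-diamine dianion), H2O (1.2 equiv), THF, 0 °C → rt; distillation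
Reagents that add atoms: none
Why: Jacobsen hydrolytic kinetic resolution acting at both oxiranes: the (R,R) catalyst hydrolyses (S)-configured alkyl oxiranes, so the meso isomer should go to an epoxy diol and the (S,S) isomer to a tetraol, leaving only the (R,R) bis-epoxide (at most a quarter of the material, its enantiopurity raised by the double selection); both stereocentres of the target are fixed here under catalyst control.

Step 3
Reactants: 3 (2R,8R)-1,2:8,9-diepoxynonane (2.5 equiv); 4 n-butylmagnesium chloride (1.0 equiv)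
Product: 5 (6S)-11-[(2R)-oxiran-2-yl]undecan-6-ol
Conditions: CuI (10 mol%), THF, −40 → −20 °C, slow addition of 4; aq NH4Cl; unreacted 3 recovered by chromatography
Reagents that add atoms: none
Why: Copper-catalysed Grignard opening of a terminal epoxide (SN2 at the CH2 carbon) leaves the carbinol carbon untouched, so the (R)-oxirane carbon becomes the (6S) carbinol (only the CIP ranking of the chains changes); the two oxiranes of 3 are equivalent by symmetry and the excess of 3 should hold double opening down.

Step 4
Reactants: 5 (6S)-11-[(2R)-oxiran-2-yl]undecan-6-ol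
Product: 6 tert-butyl(dimethyl){[(6S)-11-[(2R)-oxiran-2-yl]undecan-6-yl]oxy}silane
Conditions: TBSCl, imidazole, DMF, rt
Reagents that add atoms: TBSCl (tert-butylchlorodimethylsilane), CC(C)(C)[Si](C)(C)Cl
Why: Imidazole-promoted silyl ether formation on a secondary alcohol is routine, and the oxirane is inert to these conditions.

Step 5
Reactants: 6 silyl ether epoxide; 7 methyl propiolate (2.5 equiv)
Product: 9 methyl (5R,11S)-11-[(tert-butyldimethylsilyl)oxy]-5-hydroxyhexadec-2-ynoate, via methyl 3-lithioprop-2-ynoate 8 (not isolated)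
Conditions: 7, n-BuLi, THF, −90 → −78 °C; BF3·OEt2; then 6, −78 °C; aq NH4Cl at −78 °C
Reagents that add atoms: none
Why: Yamaguchi–Hirao alkynylation: the BF3-activated terminal epoxide is opened at its CH2 carbon by the lithium acetylide, which is stable and unreactive towards esters at −78 °C, so the (R) centre is untouched and becomes C5 of the ynoate (future C3).

Step 6
Reactants: 9 methyl (5R,11S)-11-[(tert-butyldimethylsilyl)oxy]-5-hydroxyhexadec-2-ynoate
Product: 10 methyl (5R,11S)-5,11-bis(tert-butyldimethylsilyloxy)hexadec-2-ynoate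
Conditions: TBSOTf, 2,6-lutidine, CH2Cl2, −78 → 0 °C
Reagents that add atoms: TBSOTf (tert-butyldimethylsilyl trifluoromethanesulfonate), CC(C)(C)[Si](C)(C)OS(=O)(=O)C(F)(F)F
Why: Silyl triflate silylation with a hindered, non-nucleophilic base protects the homopropargylic alcohol without amine addition to the ynoate or isomerisation to the allenoate.

Step 7
Reactants: 11 methyl (E)-3-methoxybut-2-enoate
Product: 13 (1E)-1,3-dimethoxy-1-(trimethylsilyloxy)buta-1,3-diene, via lithium dienolate 12 (not isolated)
Conditions: LiN(i-Pr)2 (from i-Pr2NH and n-BuLi), THF, −78 °C; TMSCl, −78 °C → rt; pentane, filtration, bulb-to-bulb distillation; used at once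
Reagents that add atoms: TMSCl (chlorotrimethylsilane), C[Si](C)(C)Cl
Why: Kinetic γ-deprotonation of the vinylogous ester gives the extended dienolate, and O-silylation by the hard silyl chloride gives the silyl ketene acetal diene (silyl dienol ether formation).

Step 8
Reactants: 10 methyl (5R,11S)-5,11-bis(tert-butyldimethylsilyloxy)hexadec-2-ynoate; 13 (1E)-1,3-dimethoxy-1-(trimethylsilyloxy)buta-1,3-diene (4 equiv, in portions)
Product: 16 methyl 2-[(2R,8S)-2,8-bis(tert-butyldimethylsilyloxy)tridecyl]-6-hydroxy-4-methoxybenzoate, via cyclohexa-1,4-diene cycloadduct 14 (not isolated), via aryl trimethylsilyl ether 15 (not isolated)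
Conditions: toluene (concentrated), sealed tube, 130 °C; then 10% aq citric acid, THF, rt
Reagents that add atoms: none
Why: The electron-rich trioxygenated diene 13 and the ester-polarised alkyne of 10 combine in a normal-electron-demand Diels–Alder reaction (concerted but asynchronous, or stepwise by Michael addition of the diene CH2 terminus and closure of the resulting vinyl anion onto the oxocarbenium carbon), forming C4a–C5 and C8–C8a; the doubly allylic ketal carbon of adduct 14 then ionises and methanol is lost with the C5 proton to give aryl silyl ether 15, which the mild acid work-up hydrolyses to phenol 16. The closest known reaction type is the Diels–Alder addition and aromatisation of 1-alkoxy-1-silyloxy-3-alkoxybutadienes with acetylenic esters to give resorcylates. Ring A is the only ring closed, by intermolecular [4+2] cycloaddition. No stereocentre of the product is created: the ketal carbon of 14 is a transient centre erased on aromatisation, and the silyl-protected C3 and C6' carbinols are spectators separated from the reacting carbons by the C4 methylene. The step needs regioselectivity, secured by pairing the nucleophilic unsubstituted diene terminus with the electrophilic β-carbon of the ynoate, and it needs methanol rather than silanol to leave, which is favoured because the retained oxygen ends as the hydrogen-bonded salicylate oxygen and because hydrolysis of any surviving silyl ketal on work-up also expels methanol.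

Step 9
Reactants: 16 methyl 2-[(2R,8S)-2,8-bis(tert-butyldimethylsilyloxy)tridecyl]-6-hydroxy-4-methoxybenzoate
Product: 18 (3R)-8-hydroxy-3-[(6S)-6-hydroxyundecyl]-6-methoxy-3,4-dihydro-1H-isochromen-1-one, via desilylated dihydroxy ester 17 (not isolated)
Conditions: p-TsOH·H2O (0.3 equiv), MeOH, 45 °C; then solvent exchange to toluene, 60 °C
Reagents that add atoms: none
Why: Acid-catalysed methanolysis removes both silyl ethers and the freed C3 hydroxyl closes on the ortho methyl ester by intramolecular transesterification (6-exo-trig lactonisation); no C–O bond at C3 or C6' is broken, so both configurations are retained.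

**Compound list**

1 | nona-1,8-diene | C=CCCCCCC=C | starting material
2 | 2,2'-(pentane-1,5-diyl)bis(oxirane), stereoisomer mixture | C1OC1CCCCCC1CO1 | intermediate
3 | (2R,2'R)-2,2'-(pentane-1,5-diyl)bis(oxirane) | C1[C@H](O1)CCCCC[C@@H]1CO1 | intermediate
4 | n-butylmagnesium chloride | CCCC[Mg]Cl | starting material
5 | (6S)-11-[(2R)-oxiran-2-yl]undecan-6-ol | CCCCC[C@H](O)CCCCC[C@@H]1CO1 | intermediate
6 | tert-butyl(dimethyl){[(6S)-11-[(2R)-oxiran-2-yl]undecan-6-yl]oxy}silane | CCCCC[C@H](O[Si](C)(C)C(C)(C)C)CCCCC[C@@H]1CO1 | intermediate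
7 | methyl propiolate | C#CC(=O)OC | starting material
8 | methyl 3-lithioprop-2-ynoate | [Li]C#CC(=O)OC | intermediate (not isolated)
9 | methyl (5R,11S)-11-[(tert-butyldimethylsilyl)oxy]-5-hydroxyhexadec-2-ynoate | COC(=O)C#CC[C@H](O)CCCCC[C@@H](O[Si](C)(C)C(C)(C)C)CCCCC | intermediate
10 | methyl (5R,11S)-5,11-bis(tert-butyldimethylsilyloxy)hexadec-2-ynoate | COC(=O)C#CC[C@H](O[Si](C)(C)C(C)(C)C)CCCCC[C@@H](O[Si](C)(C)C(C)(C)C)CCCCC | intermediate
11 | methyl (E)-3-methoxybut-2-enoate | CO/C(C)=C/C(=O)OC | starting material
12 | lithium (1Z)-1,3-dimethoxybuta-1,3-dien-1-olate (OLi trans to C3) | COC(=C)/C=C(\OC)O[Li] | intermediate (not isolated)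
13 | (1E)-1,3-dimethoxy-1-(trimethylsilyloxy)buta-1,3-diene | COC(=C)/C=C(\OC)O[Si](C)(C)C | intermediate
14 | methyl 2-[(2R,8S)-2,8-bis(tert-butyldimethylsilyloxy)tridecyl]-4,6-dimethoxy-6-(trimethylsilyloxy)cyclohexa-1,4-diene-1-carboxylate (both ketal epimers) | COC(=O)C1=C(C[C@H](O[Si](C)(C)C(C)(C)C)CCCCC[C@@H](O[Si](C)(C)C(C)(C)C)CCCCC)CC(OC)=CC1(OC)O[Si](C)(C)C | intermediate (not isolated)
15 | methyl 2-[(2R,8S)-2,8-bis(tert-butyldimethylsilyloxy)tridecyl]-4-methoxy-6-(trimethylsilyloxy)benzoate | COC(=O)c1c(O[Si](C)(C)C)cc(OC)cc1C[C@H](O[Si](C)(C)C(C)(C)C)CCCCC[C@@H](O[Si](C)(C)C(C)(C)C)CCCCC | intermediate (not isolated)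
16 | methyl 2-[(2R,8S)-2,8-bis(tert-butyldimethylsilyloxy)tridecyl]-6-hydroxy-4-methoxybenzoate | COC(=O)c1c(O)cc(OC)cc1C[C@H](O[Si](C)(C)C(C)(C)C)CCCCC[C@@H](O[Si](C)(C)C(C)(C)C)CCCCC | intermediate
17 | methyl 2-[(2R,8S)-2,8-dihydroxytridecyl]-6-hydroxy-4-methoxybenzoate | COC(=O)c1c(O)cc(OC)cc1C[C@H](O)CCCCC[C@@H](O)CCCCC | intermediate (not isolated)
18 | (3R)-8-hydroxy-3-[(6S)-6-hydroxyundecyl]-6-methoxy-3,4-dihydro-1H-isochromen-1-one | CCCCC[C@H](O)CCCCC[C@@H]1Cc2cc(OC)cc(O)c2C(=O)O1 | target

**Step count and risks**

Total step count: 9. Longest linear sequence: 8 steps (steps 1 to 6, 8 and 9, from nona-1,8-diene).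

Risk 1, step 8. The β-alkyl ynoate is a slow dienophile, so thermal decomposition or adventitious hydrolysis of the ketene silyl acetal may outrun cycloaddition, and part of the adduct may aromatise by loss of silanol instead of methanol. The fallback leaves the route at 6 and returns at 18, attaching a ready-made arene instead of building it:
- Epoxide 6 is opened with commercial 3,5-dimethoxyphenylmagnesium chloride (3,5-(MeO)2C6H3MgCl, CuI cat., THF, −30 → 0 °C) to give (2R,8S)-8-[(tert-butyldimethylsilyl)oxy]-1-(3,5-dimethoxyphenyl)tridecan-2-ol F1.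
- NBS (MeCN, 0 °C) should brominate the ring position ortho to the side chain and para to a methoxyl, giving (2R,8S)-1-(2-bromo-3,5-dimethoxyphenyl)-8-[(tert-butyldimethylsilyl)oxy]tridecan-2-ol F2.
- Bromine–lithium exchange on the lithium alkoxide (n-BuLi, 2.2 equiv, THF, −78 °C), trapping with CO2, then p-TsOH in MeOH followed by warming in toluene should close the lactone and remove the silyl ether, giving (3R)-3-[(6S)-6-hydroxyundecyl]-6,8-dimethoxy-3,4-dihydro-1H-isochromen-1-one F3.
- BCl3 (CH2Cl2, −78 °C) cleaves only the C8 methyl ether, which is chelated to the lactone carbonyl, and gives 18.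

Risk 2, step 3. The second oxirane of the mono-adduct is as reactive as those of 3, so over-alkylation to the doubly opened diol limits throughput even with excess 3 and recycling. The fallback sets out from 4 and returns at 6, building the two carbinols one after the other:
- 4 opens commercial (S)-epichlorohydrin (ClC[C@@H]1CO1; CuI cat., THF, −40 °C) to give (2S)-1-chloroheptan-2-ol F4, which NaOH closes to (2S)-2-pentyloxirane F5.
- Commercial hex-5-enylmagnesium bromide (CH2=CH(CH2)4MgBr, CuI cat., THF) opens F5 to (6S)-tridec-12-en-6-ol F6.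
- TBSCl/imidazole gives tert-butyl(dimethyl)[(6S)-tridec-12-en-6-yloxy]silane F7.
- mCPBA gives tert-butyl(dimethyl){[(6S)-11-(oxiran-2-yl)undecan-6-yl]oxy}silane F8 as both oxirane epimers.
- Hydrolytic kinetic resolution with (R,R)-(salen)Co(OAc) and 0.55 equiv H2O hydrolyses the (S)-oxirane epimer and leaves 6.

Risk 3, step 5. The lithiated propiolate may self-condense on any warming, and BF3 may divert the epoxide (rearrangement or fluorohydrin formation) before the C–C bond forms. The fallback sets out from 6 and returns at 10, making the ynoate by carboxylating a terminal alkyne: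
- 6 is opened with LiC≡CH·H2NCH2CH2NH2 (DMSO, rt) to give (4R,10S)-10-[(tert-butyldimethylsilyl)oxy]pentadec-1-yn-4-ol F9.
- TBSOTf/2,6-lutidine gives (4R,10S)-4,10-bis[(tert-butyldimethylsilyl)oxy]pentadec-1-yne F10.
- Deprotonation with n-BuLi (THF, −78 °C) and trapping with methyl chloroformate gives 10.

**Further compounds**

F1 | step 8 | (2R,8S)-8-[(tert-butyldimethylsilyl)oxy]-1-(3,5-dimethoxyphenyl)tridecan-2-ol | COc1cc(OC)cc(C[C@H](O)CCCCC[C@@H](O[Si](C)(C)C(C)(C)C)CCCCC)c1
F2 | step 8 | (2R,8S)-1-(2-bromo-3,5-dimethoxyphenyl)-8-[(tert-butyldimethylsilyl)oxy]tridecan-2-ol | COc1cc(OC)c(Br)c(C[C@H](O)CCCCC[C@@H](O[Si](C)(C)C(C)(C)C)CCCCC)c1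
F3 | step 8 | (3R)-3-[(6S)-6-hydroxyundecyl]-6,8-dimethoxy-3,4-dihydro-1H-isochromen-1-one | CCCCC[C@H](O)CCCCC[C@@H]1Cc2cc(OC)cc(OC)c2C(=O)O1
F4 | step 3 | (2S)-1-chloroheptan-2-ol | CCCCC[C@H](O)CCl
F5 | step 3 | (2S)-2-pentyloxirane | CCCCC[C@H]1CO1
F6 | step 3 | (6S)-tridec-12-en-6-ol | CCCCC[C@H](O)CCCCCC=C
F7 | step 3 | tert-butyl(dimethyl)[(6S)-tridec-12-en-6-yloxy]silane | CCCCC[C@H](O[Si](C)(C)C(C)(C)C)CCCCCC=C
F8 | step 3 | tert-butyl(dimethyl){[(6S)-11-(oxiran-2-yl)undecan-6-yl]oxy}silane, both oxirane epimers | CCCCC[C@H](O[Si](C)(C)C(C)(C)C)CCCCCC1CO1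
F9 | step 5 | (4R,10S)-10-[(tert-butyldimethylsilyl)oxy]pentadec-1-yn-4-ol | C#CC[C@H](O)CCCCC[C@@H](O[Si](C)(C)C(C)(C)C)CCCCC
F10 | step 5 | (4R,10S)-4,10-bis[(tert-butyldimethylsilyl)oxy]pentadec-1-yne | C#CC[C@H](O[Si](C)(C)C(C)(C)C)CCCCC[C@@H](O[Si](C)(C)C(C)(C)C)CCCCC
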